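**Reading time.** Each flask is read at 5.0 h, so what counts is how far target can grow by then.

| setting | larch | alder | noon | summer | winter |
|---|---|---|---|---|---|
| substrate | 1.1 M | 1.1 M | 2.1 M | 2.1 M | 2.1 M |
| temperature | −40 °C | −5 °C | 25 °C | −35 °C | −5 °C |
| remark | run made earlier | run made earlier |  |  |  |
| time |  |  | 5.0 h | 5.0 h | 5.0 h |

| run | time / h | target / % |
|---|---|---|
| larch | 20.0 | 10 |
| larch | 40.0 | 21 |
| larch | 60.0 | 25 |
| larch | 72.0 | 28 |
| larch | 96.0 | 36 |
| larch | 120 | 39 |
| larch | 144 | 42 |
| alder | 4.00 | 24 |
| alder | 6.00 | 24 |
| alder | 12.0 | 18 |
| alder | 20.0 | 15 |
| alder | 25.0 | 14 |

(standard deviation of a reading: 1.5 percentage points)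

1. the flask with the highest amount of target, in percent of the substrate charged ("all alike" if they lie within 1.5 percentage points) (noon / summer / winter / all alike)
2. final target, as a percentage of the substrate charged, in noon
3. final target, as a percentage of the substrate charged, in summer
4. final target, as a percentage of the substrate charged, in winter

- a species is counted by the substrate in it: one target counts as two
- a species is counted by the substrate in it: one side product counts as three
- the numbers in the tables scatter by 1.5 percentage points (one standard deviation)
- candidate steps: substrate + target -> side product; 2 substrate <-> target; substrate <-> dormant form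

**One clock.** Two substrate molecules join to make one target, so I take the growth as second-order in substrate. Target over remaining substrate then rises in step with time. Larch at 72.0 h gives 185 h. That is my pairing time: the time at which target and remaining substrate stand equal, with forward pairing unopposed.

**First doubt.** One reading carries scatter. But larch at 20.0 h gives 180 h, which is close. Larch also still climbs at 144 h, which shows that making outruns any loss there, not that loss is absent.

**Second doubt.** The clock shortens as the charge grows, so at 2.1 M larch conditions give 97.0 h. But summer stands at −35 °C, not −40 °C. With the forecast's assumed 60 kJ/mol I take a factor of 2, an assumption and not a reading. The summer clock is then 48.5 h. The reading comes much earlier than that, so summer is under kinetic control, and I commit to 9.35%.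

**Third doubt.** The clock fails in the warm. Alder stands at 24% at 4.00 h and at 24% at 6.00 h, then sinks to 14% by 25.0 h. That is a balance being eroded, which is thermodynamic control. Winter has the larger charge, so I expect it to peak above alder and then erode, still ahead of summer. Larch passes alder's peak, so warmth lowers the peak, and I expect noon to hold least.

**The forecast.** It names winter, with noon 4%, summer 9.5% and winter 27%. For winter it says: “equilibrium about 34% at 2.1 M, eroded by side product to about 27%”. My summer figure sits just below its own.

**The flasks.** Noon gives 1.43%, summer 9.85% and winter 28.6%, so winter holds most.

    substrate + target → side product (k = 0.0346 /M/min, Ea = 69.0 kJ/mol)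
    2 substrate ⇌ target (K = 0.0781 /M, k = 0.0393 /M/min, Ea = 60.0 kJ/mol, ΔH = −32.0 kJ/mol)
    substrate ⇌ dormant form (K = 1.27, k = 0.00997 /min, Ea = 99.0 kJ/mol, ΔH = 24.0 kJ/mol)
    (constants at 25 °C)

**Summer again.** Read backwards, summer's 9.85% gives a pairing time of 45.8 h, against my 48.5 h. Summer still holds 90.0% substrate at the reading, and the time allowed is a large effect on its target: 9.85% at the reading against 45.7% at 50.0 h. Left to 50.0 h, my clock puts summer at 50.8%, and the simulated flask holds 45.7% target beside 5.44% side product.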